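The route rests on disconnecting the C4a–C5 bond of ring B (locants of the decalin: C1 carries the carboxyl group, C2 a methyl, C4a and C8a the angular methyls, C5=C6 is the ring alkene). C5 is vinylic and attached to quaternary C4a, so a vinylpalladium at C5 can add to a C4=C4a alkene of a finished ring A. One intramolecular Heck reaction thereby closes ring B, creates the C4a quaternary stereocentre cis to the C8a methyl, and installs the C5=C6 alkene with its 4-methylpent-3-enyl chain. The precursor is a cyclohexene ester whose C8a carries a methyl group and a (Z)-4-bromo-8-methylnona-3,7-dienyl tether, with the C1 ester trans to the C2 methyl.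

Key step: step 8

Remark 1: the carboxyl group is carried as a methyl ester (from methyl acetoacetate), because the carbonyl at C1 is shielded by quaternary C8a and by C2 and is best unmasked at the end by SN2 demethylation instead of hydrolysis.
Remark 2: compounds 4 and 5 are racemic and their SMILES show the enantiomer that step 3 carries forward; from 6 onward every compound is a single enantiomer.
Remark 3: stereochemical arguments use the decalin locants of the target for ring A as well (C1, C2, C3, C4, C4a, C8a); systematic names keep their own locants.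

Step 1
Reactants: 1 methyl acetoacetate (2 equiv); 2 acetaldehyde
Product: 4 rac-methyl (1S,6R)-2,6-dimethyl-4-oxocyclohex-2-ene-1-carboxylate (trans), via dimethyl 2,4-diacetyl-3-methylpentanedioate 3 (not isolated)
Conditions: piperidine (cat.), neat, 0 °C to rt; then NaOMe (0.3 equiv), MeOH, reflux
Reagents that add atoms: none
Why: Knoevenagel condensation and Michael addition join two acetoacetate units to acetaldehyde, and intramolecular aldol condensation with methoxide-induced loss of the ester α to the ring ketone (a Hagemann-type cyclohexenone synthesis) should give 4, whose epimerisable ester carbon is expected to settle trans to the neighbouring methyl under the basic conditions.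

Step 2
Reactants: 4 rac-methyl (1S,6R)-2,6-dimethyl-4-oxocyclohex-2-ene-1-carboxylate
Product: 5 rac-methyl (1S,6R)-2,3,6-trimethyl-4-oxocyclohex-2-ene-1-carboxylate (trans)
Conditions: NaOMe (1.05 equiv), MeOH, 0 °C; MeI, reflux; chromatography
Reagents that add atoms: iodomethane (CI)
Why: C-alkylation of the extended (vinylogous) dienolate of a Hagemann-type ester takes place at the carbon α to the ketone (the later C4a), and reconjugation in the basic medium re-equilibrates the ester carbon toward the trans isomer, any cis isomer being removed on silica.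

Step 3
Reactants: 5 rac-methyl (1S,6R)-2,3,6-trimethyl-4-oxocyclohex-2-ene-1-carboxylate
Product: 6 methyl (1S,4S,6R)-4-hydroxy-2,3,6-trimethylcyclohex-2-ene-1-carboxylate
Conditions: (R)-2-methyl-CBS-oxazaborolidine [(3aR)-1-methyl-3,3-diphenyltetrahydro-1H,3H-pyrrolo[1,2-c][1,3,2]oxazaborole] (0.2 equiv), catecholborane (0.6 equiv), toluene, −78 °C; chromatography
Reagents that add atoms: none
Why: Corey–Bakshi–Shibata reduction run as a resolution, in which the face chosen by the (R)-catalyst (alkenyl side as the large group) coincides for the (1S,6R) enantiomer with the substrate-preferred delivery that places the hydroxyl cis to the C6 methyl, so this enantiomer should give the (4S)-alcohol while the mismatched (1R,6S) ketone reacts slowly and is separated as ketone or as the 4,6-trans alcohol.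

Step 4
Reactants: 6 methyl (1S,4S,6R)-4-hydroxy-2,3,6-trimethylcyclohex-2-ene-1-carboxylate
Product: 8 methyl (1S,2R,6R)-2,3,6-trimethyl-2-(2-oxoethyl)cyclohex-3-ene-1-carboxylate, via allyl vinyl ether 7 (not isolated)
Conditions: ethyl vinyl ether (excess), Hg(OAc)2 (cat.), reflux; then toluene, 190 °C, sealed tube
Reagents that add atoms: ethyl vinyl ether (C=COCC)
Why: Transetherification gives the allyl vinyl ether, and its Claisen rearrangement is suprafacial, so the CH2CHO unit should arrive at the later C8a on the face that carried the C4 oxygen (cis to the C2 methyl, trans to the ester), creating the quaternary stereocentre by 1,3-chirality transfer and moving the alkene to C4=C4a.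

Step 5
Reactants: 8 methyl (1S,2R,6R)-2,3,6-trimethyl-2-(2-oxoethyl)cyclohex-3-ene-1-carboxylate
Product: 10 methyl (1S,2R,6R)-2,3,6-trimethyl-2-(3-oxopropyl)cyclohex-3-ene-1-carboxylate, via methyl enol ether 9 (not isolated)
Conditions: Ph3P(CH2OMe)Cl, KN(SiMe3)2, THF, 0 °C; then 1 M aq. HCl, THF, rt
Reagents that add atoms: (methoxymethyl)triphenylphosphonium chloride (COC[P+](c1ccccc1)(c1ccccc1)c1ccccc1.[Cl-]); water (O)
Why: Wittig methoxymethylenation followed by acid hydrolysis of the enol ether is the standard one-carbon homologation of an aldehyde, and the hindered ester and the quaternary centre next to the chain are untouched.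

Step 6
Reactants: 10 methyl (1S,2R,6R)-2,3,6-trimethyl-2-(3-oxopropyl)cyclohex-3-ene-1-carboxylate
Product: 11 methyl (1S,2R,6R)-2-(4,4-dibromobut-3-en-1-yl)-2,3,6-trimethylcyclohex-3-ene-1-carboxylate
Conditions: CBr4, PPh3, Zn, CH2Cl2, rt; then 10, 0 °C to rt
Reagents that add atoms: carbon tetrabromide (BrC(Br)(Br)Br)
Why: Ramirez dibromoolefination (the first stage of the Corey–Fuchs sequence) converts the aldehyde into the 1,1-dibromoalkene under neutral conditions that leave the ester and the ring alkene alone.

Step 7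
Reactants: 11 methyl (1S,2R,6R)-2-(4,4-dibromobut-3-en-1-yl)-2,3,6-trimethylcyclohex-3-ene-1-carboxylate; 12 5-bromo-2-methylpent-2-ene
Product: 14 methyl (1S,2R,6R)-2-[(3Z)-4-bromo-8-methylnona-3,7-dien-1-yl]-2,3,6-trimethylcyclohex-3-ene-1-carboxylate, via (4-methylpent-3-enyl)zinc bromide 13 (not isolated)
Conditions: 12, Zn, LiCl, THF, 50 °C; then 11, PdCl2(DPEphos) (cat.; DPEphos = bis(2-diphenylphosphinophenyl) ether), THF, 0 °C to rt
Reagents that add atoms: none
Why: In the Negishi coupling of a 1,1-dibromoalkene with an alkylzinc halide, oxidative addition takes place at the less hindered bromine trans to the chain, so a single alkylation should leave the bromine cis to the tether, which is the Z vinyl bromide, and the ester tolerates the organozinc reagent.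

Step 8
Reactants: 14 methyl (1S,2R,6R)-2-[(3Z)-4-bromo-8-methylnona-3,7-dien-1-yl]-2,3,6-trimethylcyclohex-3-ene-1-carboxylate
Product: 15 methyl (1S,2R,4aR,8aR)-2,4a,8a-trimethyl-5-(4-methylpent-3-en-1-yl)-1,2,4a,7,8,8a-hexahydronaphthalene-1-carboxylate
Conditions: Pd(OAc)2 (10 mol%), PPh3 (30 mol%), Ag2CO3, MeCN, 80 °C
Reagents that add atoms: none
Why: Zerovalent palladium, formed in the flask from Pd(OAc)2 and PPh3, inserts into the C5–Br bond with retention of the Z geometry, the C5–Pd bond adds syn across the C4=C4a alkene of ring A so that C5 bonds to C4a, and syn β-hydride loss from C3 releases the C3=C4 alkene. The closest known reaction type is the intramolecular Heck cyclisation that builds an all-carbon quaternary centre, including cases beside an existing quaternary carbon. Ring B closes in the 6-exo-trig mode (C4a inside the new ring, C4 outside), and the vinyl unit ends up endocyclic as C5=C6 with the 4-methylpent-3-enyl chain already on C5. The new stereocentre C4a is controlled by C8a, because the three-atom tether C8–C7–C6 lies on the face opposite the C8a methyl and can deliver C5 only to that face, which forces a cis ring fusion with the two angular methyls cis. The step needs 6-exo instead of 7-endo insertion and a single elimination product; the short tether secures the first, and the second follows because C4a has no hydrogen and, on the face where the palladium hydride is generated, C2 offers only its methyl group, so the alkene should not move past C3=C4 and C2 is not scrambled. Ag2CO3 removes bromide, which should speed insertion at the hindered alkene, and takes up the HBr.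

Step 9
Reactants: 15 methyl (1S,2R,4aR,8aR)-2,4a,8a-trimethyl-5-(4-methylpent-3-en-1-yl)-1,2,4a,7,8,8a-hexahydronaphthalene-1-carboxylate
Product: 16 methyl (1S,2R,4aR,8aR)-2,4a,8a-trimethyl-5-(4-methylpent-3-en-1-yl)-1,2,3,4,4a,7,8,8a-octahydronaphthalene-1-carboxylate
Conditions: 2-nitrobenzenesulfonyl hydrazide, Et3N, CH2Cl2, rt
Reagents that add atoms: none
Why: Diimide reduction transfers hydrogen in a concerted syn fashion much faster to the cis-disubstituted C3=C4 alkene than to the two trisubstituted alkenes, and no stereocentre is made or touched.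

Step 10
Reactants: 16 methyl (1S,2R,4aR,8aR)-2,4a,8a-trimethyl-5-(4-methylpent-3-en-1-yl)-1,2,3,4,4a,7,8,8a-octahydronaphthalene-1-carboxylate
Product: 17 (1S,2R,4aR,8aR)-2,4a,8a-trimethyl-5-(4-methylpent-3-en-1-yl)-1,2,3,4,4a,7,8,8a-octahydronaphthalene-1-carboxylic acid
Conditions: NaSEt, DMF, 100 °C; then 1 M aq. HCl
Reagents that add atoms: none
Why: SN2 demethylation by thiolate attacks the unhindered O-methyl carbon instead of the shielded carbonyl group, and the weakly basic medium should not epimerise C1.

Step 11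
Reactants: 17 (1S,2R,4aR,8aR)-2,4a,8a-trimethyl-5-(4-methylpent-3-en-1-yl)-1,2,3,4,4a,7,8,8a-octahydronaphthalene-1-carboxylic acid; 18 (R)-solketal, [(4R)-2,2-dimethyl-1,3-dioxolan-4-yl]methanol
Product: 20 [(4S)-2,2-dimethyl-1,3-dioxolan-4-yl]methyl (1S,2R,4aR,8aR)-2,4a,8a-trimethyl-5-(4-methylpent-3-en-1-yl)-1,2,3,4,4a,7,8,8a-octahydronaphthalene-1-carboxylate, via 2,4,6-trichlorobenzoic mixed anhydride 19 (not isolated)
Conditions: 2,4,6-trichlorobenzoyl chloride, Et3N, THF, rt; then 18, DMAP, toluene, rt
Reagents that add atoms: none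
Why: Yamaguchi esterification, in which DMAP attacks the aliphatic carbonyl of the mixed anhydride (the aroyl carbonyl is blocked by two ortho chlorines) and the acylpyridinium acylates the primary hydroxyl of solketal without involving the dioxolane stereocentre.

Step 12
Reactants: 20 [(4S)-2,2-dimethyl-1,3-dioxolan-4-yl]methyl ester of acid 17
Product: 21 (2S)-2,3-dihydroxypropyl (1S,2R,4aR,8aR)-2,4a,8a-trimethyl-5-(4-methylpent-3-en-1-yl)-1,2,3,4,4a,7,8,8a-octahydronaphthalene-1-carboxylate
Conditions: AcOH–H2O 4:1, 40 °C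
Reagents that add atoms: none
Why: Mild acid hydrolysis of a terminal acetonide, under which the hindered acyl group should resist 1,2-migration and the trisubstituted alkenes should survive.

Step 13
Reactants: 21 (2S)-2,3-dihydroxypropyl ester of acid 17
Product: 22 (2S)-3-(acetyloxy)-2-hydroxypropyl (1S,2R,4aR,8aR)-2,4a,8a-trimethyl-5-(4-methylpent-3-en-1-yl)-1,2,3,4,4a,7,8,8a-octahydronaphthalene-1-carboxylate (target)
Conditions: AcCl, 2,4,6-collidine, CH2Cl2, −78 °C
Reagents that add atoms: acetyl chloride (CC(Cl)=O)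
Why: Kinetically selective acylation of the primary over the secondary hydroxyl with an acid chloride and a hindered pyridine base at low temperature should give the 1-O-acyl-3-O-acetyl-sn-glycerol pattern of the target.

Compound list
1 | methyl acetoacetate | COC(=O)CC(C)=O | starting material
2 | acetaldehyde | CC=O | starting material
3 | dimethyl 2,4-diacetyl-3-methylpentanedioate (mixture of diastereomers) | COC(=O)C(C(C)=O)C(C)C(C(C)=O)C(=O)OC | intermediate (not isolated)
4 | rac-methyl (1S,6R)-2,6-dimethyl-4-oxocyclohex-2-ene-1-carboxylate | COC(=O)[C@H]1[C@H](C)CC(=O)C=C1C | intermediate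
5 | rac-methyl (1S,6R)-2,3,6-trimethyl-4-oxocyclohex-2-ene-1-carboxylate | COC(=O)[C@H]1[C@H](C)CC(=O)C(C)=C1C | intermediate
6 | methyl (1S,4S,6R)-4-hydroxy-2,3,6-trimethylcyclohex-2-ene-1-carboxylate | COC(=O)[C@H]1[C@H](C)C[C@H](O)C(C)=C1C | intermediate
7 | methyl (1S,4S,6R)-4-(ethenyloxy)-2,3,6-trimethylcyclohex-2-ene-1-carboxylate | COC(=O)[C@H]1[C@H](C)C[C@H](OC=C)C(C)=C1C | intermediate (not isolated)
8 | methyl (1S,2R,6R)-2,3,6-trimethyl-2-(2-oxoethyl)cyclohex-3-ene-1-carboxylate | COC(=O)[C@H]1[C@H](C)CC=C(C)[C@]1(C)CC=O | intermediate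
9 | methyl (1S,2R,6R)-2-(3-methoxyprop-2-en-1-yl)-2,3,6-trimethylcyclohex-3-ene-1-carboxylate (E/Z mixture) | COC(=O)[C@H]1[C@H](C)CC=C(C)[C@]1(C)CC=COC | intermediate (not isolated)
10 | methyl (1S,2R,6R)-2,3,6-trimethyl-2-(3-oxopropyl)cyclohex-3-ene-1-carboxylate | COC(=O)[C@H]1[C@H](C)CC=C(C)[C@]1(C)CCC=O | intermediate
11 | methyl (1S,2R,6R)-2-(4,4-dibromobut-3-en-1-yl)-2,3,6-trimethylcyclohex-3-ene-1-carboxylate | COC(=O)[C@H]1[C@H](C)CC=C(C)[C@]1(C)CCC=C(Br)Br | intermediate
12 | 5-bromo-2-methylpent-2-ene | CC(C)=CCCBr | starting material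
13 | (4-methylpent-3-enyl)zinc bromide | CC(C)=CCC[Zn]Br | intermediate (not isolated)
14 | methyl (1S,2R,6R)-2-[(3Z)-4-bromo-8-methylnona-3,7-dien-1-yl]-2,3,6-trimethylcyclohex-3-ene-1-carboxylate | COC(=O)[C@H]1[C@H](C)CC=C(C)[C@]1(C)CC/C=C(\Br)CCC=C(C)C | intermediate
15 | methyl (1S,2R,4aR,8aR)-2,4a,8a-trimethyl-5-(4-methylpent-3-en-1-yl)-1,2,4a,7,8,8a-hexahydronaphthalene-1-carboxylate (cis-fused) | COC(=O)[C@H]1[C@H](C)C=C[C@]2(C)C(CCC=C(C)C)=CCC[C@]12C | intermediate
16 | methyl (1S,2R,4aR,8aR)-2,4a,8a-trimethyl-5-(4-methylpent-3-en-1-yl)-1,2,3,4,4a,7,8,8a-octahydronaphthalene-1-carboxylate | COC(=O)[C@H]1[C@H](C)CC[C@]2(C)C(CCC=C(C)C)=CCC[C@]12C | intermediate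
17 | (1S,2R,4aR,8aR)-2,4a,8a-trimethyl-5-(4-methylpent-3-en-1-yl)-1,2,3,4,4a,7,8,8a-octahydronaphthalene-1-carboxylic acid | OC(=O)[C@H]1[C@H](C)CC[C@]2(C)C(CCC=C(C)C)=CCC[C@]12C | intermediate
18 | (R)-solketal, [(4R)-2,2-dimethyl-1,3-dioxolan-4-yl]methanol | CC1(C)OC[C@H](O1)CO | starting material
19 | mixed anhydride of acid 17 and 2,4,6-trichlorobenzoic acid | O=C(OC(=O)c1c(Cl)cc(Cl)cc1Cl)[C@H]1[C@H](C)CC[C@]2(C)C(CCC=C(C)C)=CCC[C@]12C | intermediate (not isolated)
20 | [(4S)-2,2-dimethyl-1,3-dioxolan-4-yl]methyl (1S,2R,4aR,8aR)-2,4a,8a-trimethyl-5-(4-methylpent-3-en-1-yl)-1,2,3,4,4a,7,8,8a-octahydronaphthalene-1-carboxylate | CC1(C)OC[C@H](O1)COC(=O)[C@H]2[C@H](C)CC[C@]3(C)C(CCC=C(C)C)=CCC[C@]23C | intermediate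
21 | (2S)-2,3-dihydroxypropyl (1S,2R,4aR,8aR)-2,4a,8a-trimethyl-5-(4-methylpent-3-en-1-yl)-1,2,3,4,4a,7,8,8a-octahydronaphthalene-1-carboxylate | OC[C@H](O)COC(=O)[C@H]1[C@H](C)CC[C@]2(C)C(CCC=C(C)C)=CCC[C@]12C | intermediate
22 | (2S)-3-(acetyloxy)-2-hydroxypropyl (1S,2R,4aR,8aR)-2,4a,8a-trimethyl-5-(4-methylpent-3-en-1-yl)-1,2,3,4,4a,7,8,8a-octahydronaphthalene-1-carboxylate | CC(=O)OC[C@H](O)COC(=O)[C@H]1[C@H](C)CC[C@]2(C)C(CCC=C(C)C)=CCC[C@]12C | target

Total step count: 13. Longest linear sequence: 13 steps (1 and 2 to 22); 12 and 18 enter without steps of their own.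

Steps most likely to fail

Step 8. Carbopalladation at the fully substituted C4a beside quaternary C8a may be slower than protodebromination or catalyst decay, so that ring B does not close. The fallback forms the same C4a–C5 bond from a ketone enolate instead of by alkene insertion; it sets out from 11 and returns at 15. Hydroboration–oxidation of the ring alkene of 11 (BH3·SMe2, THF, 0 °C; then NaBO3·4H2O) should give methyl 2-(4,4-dibromobut-3-en-1-yl)-4-hydroxy-2,3,6-trimethylcyclohexane-1-carboxylate F1, with boron going to the less substituted C4. Dess–Martin oxidation gives methyl 2-(4,4-dibromobut-3-en-1-yl)-2,3,6-trimethyl-4-oxocyclohexane-1-carboxylate F2. The Negishi coupling of step 7 with 13 then gives methyl 2-[(3Z)-4-bromo-8-methylnona-3,7-dien-1-yl]-2,3,6-trimethyl-4-oxocyclohexane-1-carboxylate F3. Palladium-catalysed intramolecular α-alkenylation of the ketone (Pd(PPh3)4, t-BuOK, THF, 60 °C) should join the C4a enolate carbon to C5 on the tether face and give methyl cis-fused 2,4a,8a-trimethyl-5-(4-methylpent-3-en-1-yl)-4-oxo-1,2,3,4,4a,7,8,8a-octahydronaphthalene-1-carboxylate F4; closure at C3 would need an eight-membered bridged ring. Enolisation toward C3, the only direction left (KN(SiMe3)2, PhNTf2, THF, −78 °C), gives methyl cis-fused 2,4a,8a-trimethyl-5-(4-methylpent-3-en-1-yl)-4-(trifluoromethanesulfonyloxy)-1,2,4a,7,8,8a-hexahydronaphthalene-1-carboxylate F5. Reduction of the enol triflate (Pd(OAc)2, PPh3, HCO2H, Et3N, DMF, 60 °C) gives 15.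

Step 3. Discrimination between the two enantiomers of 5 may be incomplete: substrate-controlled reduction of the mismatched enantiomer would erode the enantiomeric purity of 6. The fallback separates diastereoselection from enantioselection; it sets out from 5 and returns at 6. Luche reduction (NaBH4, CeCl3·7H2O, MeOH, −40 °C) should give the racemic 4,6-cis alcohol, that is 6 together with its enantiomer methyl (1R,4R,6S)-4-hydroxy-2,3,6-trimethylcyclohex-2-ene-1-carboxylate F6. Lipase-mediated acylation (Novozym 435, vinyl acetate, hexane, 30 °C), run slightly past half conversion, should acetylate the (4R)-carbinol, as the usual size rule for lipases predicts, to methyl (1R,4R,6S)-4-(acetyloxy)-2,3,6-trimethylcyclohex-2-ene-1-carboxylate F7. Unreacted 6 is separated by chromatography.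

Step 4. Vinyl transfer to the hindered secondary alcohol may stay incomplete, and thermal elimination to a diene may compete with rearrangement onto a fully substituted alkene carbon. The fallback delivers the two-carbon unit through a ketene N,O-acetal and reaches the aldehyde by a separate reduction; it sets out from 6 and returns at 8. Eschenmoser–Claisen rearrangement (N,N-dimethylacetamide dimethyl acetal, xylene, 140 °C) should give, with the same suprafacial transfer, methyl (1S,2R,6R)-2-[2-(dimethylamino)-2-oxoethyl]-2,3,6-trimethylcyclohex-3-ene-1-carboxylate F8. Chemoselective reduction of the tertiary amide in the presence of the ester (Cp2Zr(H)Cl, THF, rt) gives 8.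

Further compounds
F1 | step 8 | methyl 2-(4,4-dibromobut-3-en-1-yl)-4-hydroxy-2,3,6-trimethylcyclohexane-1-carboxylate (C1, C2, C6 as in 11; mixture at C3 and C4) | COC(=O)[C@H]1[C@H](C)CC(O)C(C)[C@]1(C)CCC=C(Br)Br
F2 | step 8 | methyl 2-(4,4-dibromobut-3-en-1-yl)-2,3,6-trimethyl-4-oxocyclohexane-1-carboxylate (C1, C2, C6 as in 11; mixture at C3) | COC(=O)[C@H]1[C@H](C)CC(=O)C(C)[C@]1(C)CCC=C(Br)Br
F3 | step 8 | methyl 2-[(3Z)-4-bromo-8-methylnona-3,7-dien-1-yl]-2,3,6-trimethyl-4-oxocyclohexane-1-carboxylate (C1, C2, C6 as in 14; mixture at C3) | COC(=O)[C@H]1[C@H](C)CC(=O)C(C)[C@]1(C)CC/C=C(\Br)CCC=C(C)C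
F4 | step 8 | methyl cis-fused 2,4a,8a-trimethyl-5-(4-methylpent-3-en-1-yl)-4-oxo-1,2,3,4,4a,7,8,8a-octahydronaphthalene-1-carboxylate (configuration as in 16) | COC(=O)[C@H]1[C@H](C)CC(=O)[C@]2(C)C(CCC=C(C)C)=CCC[C@]12C
F5 | step 8 | methyl cis-fused 2,4a,8a-trimethyl-5-(4-methylpent-3-en-1-yl)-4-(trifluoromethanesulfonyloxy)-1,2,4a,7,8,8a-hexahydronaphthalene-1-carboxylate (configuration as in 15) | COC(=O)[C@H]1[C@H](C)C=C(OS(=O)(=O)C(F)(F)F)[C@]2(C)C(CCC=C(C)C)=CCC[C@]12C
F6 | step 3 | methyl (1R,4R,6S)-4-hydroxy-2,3,6-trimethylcyclohex-2-ene-1-carboxylate | COC(=O)[C@@H]1[C@@H](C)C[C@@H](O)C(C)=C1C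
F7 | step 3 | methyl (1R,4R,6S)-4-(acetyloxy)-2,3,6-trimethylcyclohex-2-ene-1-carboxylate | COC(=O)[C@@H]1[C@@H](C)C[C@@H](OC(C)=O)C(C)=C1C
F8 | step 4 | methyl (1S,2R,6R)-2-[2-(dimethylamino)-2-oxoethyl]-2,3,6-trimethylcyclohex-3-ene-1-carboxylate | COC(=O)[C@H]1[C@H](C)CC=C(C)[C@]1(C)CC(=O)N(C)C
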